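**Remarks (assumptions)**
- Atoms carry daucane numbers in every intermediate: C1 (quaternary, CH3-15), C2, C3, C4 (OH, isopropyl), C5 (ring-fusion CH), C6 (ester oxygen), C7=C8 (CH3-14 on C8), C9, C10.
- The chiral-imine Michael addition of step 2 is taken to follow its usual sense, the (R)-amine giving the (S)-configured quaternary carbon. If the sense were the opposite, the (S)-amine would be used.
- 4-[(tert-Butyldimethylsilyl)oxy]benzoic acid is taken as a purchasable compound; otherwise it is one operation from 4-hydroxybenzoic acid.

## Structural features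

The target is a daucane-type sesquiterpenoid monoester: a hydroazulene in which a cyclopentane (C1–C5) and a cycloheptene (C1, C5–C10) share the C1–C5 bond. The four stereocentres C1, C4, C5 and C6 are contiguous around C5. The ring fusion is trans (H5 anti to CH3-15), the C4 hydroxyl is cis to CH3-15, and the C6 oxygen is trans to the C4 hydroxyl and allylic to the trisubstituted C7=C8 bond. C5 lies between the quaternary C1 and the fully substituted C4, so its configuration is best set by a stereospecific event and not by a reagent approaching it. Fragile elements are the tertiary C4 alcohol β to the C6 oxygen (dehydration, and retro-aldol once C6 is a ketone), the allylic ester and the free phenol. The real difficulty is the trans-fused 5–7 skeleton with the angular methyl next to the C4/C5/C6 array. The key step exploits the triad C1–C5–C6: at the C6-ketone level the array O4–C4–C5(H)–C6=O with C1 on C5 is the product pattern of a pinacol-type shift of C1 from C6 to C5. Undoing that shift turns the hydroazulene into a decalin made of the six-membered rings C1–C6 (ring B) and C1, C6–C10 (ring A).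

## Logic of the disconnections

**20 ⇒ 19 ⇒ 17 + 18.** The phenol O–H is masked as a silyl ether and the ester C6–O–C(=O) bond is cut. This separates the aromatic acid from the terpenoid core and leaves acylation for the end. The forward acylation has to choose the secondary allylic hydroxyl of 17 over the tertiary one, which their different substitution secures.

**17 ⇒ 16.** The C6–H bond is cut (ketone reduction). This removes one stereocentre and exposes the β-hydroxy ketone O4–C4–C5–C6=O. The forward step must deliver hydride to the C6 face on the side of O4; the C4 hydroxyl can be used as the delivering group.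

**16 ⇒ 13 (through 14 and 15).** The C8–CH3 bond is cut. The ring A precursor then needs no methyl and no stereocentre at C8, so the bicyclic starting ketone is the simplest known one. The forward step is a conjugate methylation with re-oxidation, which is regiospecific because only the C7/C8 side of the ketone can desaturate.

**13 ⇒ 12 (key disconnection).** The C5–C1 bond is cut and C1 is returned to C6, so the trans-fused hydroazulenone becomes a cis-decalin in which C6 is a tertiary carbinol and C5 carries a sulfonate. This replaces a 5–7 skeleton by two six-membered rings that come from annulation chemistry. It also reduces the four contiguous centres to an all-cis O4/O5/O6 triad on the face of CH3-15. In one sentence: 12, a cis-decalin triol monomesylate, is converted by a 1,2-shift of its ring-fusion bond into 13. The forward step demands that the C5–O bond be equatorial and anti to C6–C1, and that C1 migrate in preference to C3.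

**12 ⇒ 11 ⇒ 9 (through 10).** The sulfonate S–O bond and then the C5–O and C6–O bonds are cut (cis-dihydroxylation of C5=C6). Three oxygen-bearing centres are reduced to one, the C4 carbinol. The forward osmylation must occur on the proximal alkene and on the face of the C4 hydroxyl, which is also the face of CH3-15, so delivery by that hydroxyl is required.

**9 ⇒ 8.** The C4–isopropyl bond is cut (1,2-addition to the dienone). The forward step must add anti to the angular methyl and in the 1,2 sense.

**8 ⇒ 7.** The C7=C8 bond is removed (dehydrogenation). This places the unsaturation of the later cycloheptenone before the shift, so that the shift itself delivers a conjugated enone.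

**7 ⇒ 6 ⇒ 3 + 4 ⇒ 1 + 2 (through 5).** The C5=C6 bond (aldol condensation) and the C1–C2 bond (Michael addition) are cut. One catalyst-free, auxiliary-controlled C–C bond formation sets C1, the only stereocentre that is not relayed. The demand is face selectivity in the Michael addition of the chiral secondary enamine.

## Other disconnections considered

**Alternative 1:** (the first that comes to mind) Cut C7=C8 and close the seven-membered ring by ring-closing metathesis of the cyclopentyl vinyl ketone A1, which would give 16. The metathesis settles none of the stereocentres. A1 already carries C1, C4 and C5, including the trans C1/C5 relationship between a quaternary and a tertiary carbon, on a cyclopentane where no ring relays the configuration. The hard part is therefore only moved into the synthesis of A1. In addition, closing a trisubstituted enone next to a quaternary carbon is a demanding metathesis. The chosen plan sets C5 in the same step that creates the skeleton.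

**Alternative 2:** Cut C4–C5 (the β-hydroxy ketone retron) and close the five-membered ring by intramolecular aldol addition of the cycloheptenone A2, which would give 16. The tether reaches the enolate from the face of C2, and the aldol is reversible. The C4 and C5 centres would therefore be under thermodynamic control, with no element that enforces the trans fusion or the C4 configuration. Enolization can also start at C9, C3 or the isopropyl methine. A2 still needs an asymmetric construction of its lone quaternary centre, so the step count is not lower and the stereochemistry is less secure than with a stereospecific 1,2-shift.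

**Alternative 3:** Excise C7, a single-atom edit: the hydrindanone A3 would be ring-expanded through its silyl enol ether A4 (cyclopropanation, then oxidative ring opening) to 16. A3 is a trans-fused hydrindan-4-one with an enolizable ring-fusion hydrogen, a ring fusion expected to be less stable than the cis one, so every enolization endangers C5. The enol ether A4 has to form towards C8 and not towards C5. The substitution pattern of A3 (carbinol next to the ring-fusion CH, not next to the quaternary carbon) does not map onto the common annulation-derived hydrindenones, so A3 needs a long synthesis of its own. The insertion postpones the stereochemical problem without solving it.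

Key step: step 8

## Route

Step 1
Reactants: 1 2-methylcyclohexanone (racemic); 2 (R)-1-phenylethylamine
Product: 3 (1R)-N-(2-methylcyclohexylidene)-1-phenylethanamine (mixture at the ring methine)
Conditions: cat. TsOH, toluene, reflux, Dean–Stark
Reagents that add atoms: none
Why: Imine condensation with azeotropic removal of water; the ring stereocentre does not matter because it is erased in the secondary enamine tautomer that reacts in step 2.

Step 2
Reactants: 3 (1R)-N-(2-methylcyclohexylidene)-1-phenylethanamine; 4 methyl vinyl ketone
Product: 6 (S)-2-methyl-2-(3-oxobutyl)cyclohexan-1-one, via Michael adduct imine 5 (not isolated)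
Conditions: THF, 40 °C; then 20% aq. AcOH, rt
Reagents that add atoms: water O
Why: Deracemizing Michael addition of a chiral imine through its more substituted secondary enamine (compact aza-ene-like transition state with internal N–H transfer); the phenylethyl group shields one enamine face and should set the quaternary C1 as (S); hydrolysis returns the amine.

Step 3
Reactants: 6 (S)-2-methyl-2-(3-oxobutyl)cyclohexan-1-one
Product: 7 (S)-4a-methyl-4,4a,5,6,7,8-hexahydronaphthalen-2(3H)-one
Conditions: NaOMe, MeOH, 60 °C
Reagents that add atoms: none
Why: Intramolecular aldol condensation (second stage of a Robinson annulation) forms the C5=C6 bond; the quaternary centre cannot epimerize.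

Step 4
Reactants: 7 (S)-4a-methyl-4,4a,5,6,7,8-hexahydronaphthalen-2(3H)-one
Product: 8 (S)-4a-methyl-4,4a,5,6-tetrahydronaphthalen-2(3H)-one
Conditions: chloranil, t-BuOH, reflux
Reagents that add atoms: none
Why: Quinone dehydrogenation of an enone through its extended dienol (hydride abstraction at C8), the standard way to turn a ring-fusion enone into the linear dienone; it installs C7=C8.

Step 5
Reactants: 8 (S)-4a-methyl-4,4a,5,6-tetrahydronaphthalen-2(3H)-one
Product: 9 (2R,4aS)-4a-methyl-2-(propan-2-yl)-2,3,4,4a,5,6-hexahydronaphthalen-2-ol
Conditions: i-PrMgCl, anhydrous CeCl3, THF, −78 °C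
Reagents that add atoms: isopropylmagnesium chloride CC(C)[Mg]Cl
Why: Organocerium 1,2-addition (suppresses enolization, reduction and 1,6-addition); axial attack anti to the angular methyl, the course hydride takes on the same ring system, should place the C4 hydroxyl cis to CH3-15.

Step 6
Reactants: 9 (2R,4aS)-4a-methyl-2-(propan-2-yl)-2,3,4,4a,5,6-hexahydronaphthalen-2-ol
Product: 11 (1S,2R,4aS,8aR)-4a-methyl-2-(propan-2-yl)-1,2,3,4,4a,5,6,8a-octahydronaphthalene-1,2,8a-triol, via osmate ester 10 (not isolated)
Conditions: OsO4 (1.05 equiv), TMEDA, CH2Cl2, −78 °C; then aq. Na2SO3, THF, 60 °C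
Reagents that add atoms: osmium tetroxide O=[Os](=O)(=O)=O
Why: Hydrogen-bond-directed osmylation with the OsO4·TMEDA complex: the C4 hydroxyl binds the reagent and delivers it to the proximal C5=C6 bond on its own face (the face of CH3-15), which should give the all-cis O4/O5/O6 triad on a cis-decalin; C7=C8 has no directing group.

Step 7
Reactants: 11 (1S,2R,4aS,8aR)-4a-methyl-2-(propan-2-yl)-1,2,3,4,4a,5,6,8a-octahydronaphthalene-1,2,8a-triol
Product: 12 (1S,2R,4aS,8aR)-2,8a-dihydroxy-4a-methyl-2-(propan-2-yl)-1,2,3,4,4a,5,6,8a-octahydronaphthalen-1-yl methanesulfonate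
Conditions: MsCl (1.1 equiv), Et3N, CH2Cl2, −20 °C
Reagents that add atoms: methanesulfonyl chloride CS(=O)(=O)Cl
Why: Sulfonylation through sulfene is selective for the only secondary hydroxyl (C5); the two tertiary hydroxyls should not react under these conditions.

Step 8
Reactants: 12 (1S,2R,4aS,8aR)-2,8a-dihydroxy-4a-methyl-2-(propan-2-yl)-1,2,3,4,4a,5,6,8a-octahydronaphthalen-1-yl methanesulfonate
Product: 13 (3R,3aR,8aS)-3-hydroxy-8a-methyl-3-(propan-2-yl)-2,3,3a,7,8,8a-hexahydroazulen-4(1H)-one
Conditions: Et3Al (3 equiv), CH2Cl2, −78 to 0 °C; aq. Rochelle salt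
Reagents that add atoms: none
Why: Pinacol-type (semipinacol) 1,2-shift of a vicinal diol monosulfonate promoted by an organoaluminium reagent, the reaction type by which decalin diol monosulfonates are converted into hydroazulenones; the two tertiary hydroxyls become aluminium alkoxides and the aluminium also assists departure of the mesylate. In the favoured chair of ring B (isopropyl equatorial, C1 methyl equatorial to ring B) the C5–OMs bond is equatorial and antiperiplanar to the ring-fusion bond C6–C1, so C1 migrates from C6 to C5 while O6 becomes the carbonyl oxygen. The cyclopentane (C1–C5) is thereby formed by ring contraction of ring B and the cycloheptenone by the complementary one-carbon expansion of ring A, both in the same suprafacial shift; no ring is closed by an external bond. C5 is set by inversion (C1 enters anti to the mesylate), C1 migrates with retention and C4 is not touched, so the all-cis arrangement of CH3-15, O4, O5 and O6 in 12 is translated into H5 anti to CH3-15 (trans fusion) with the C4 hydroxyl cis to CH3-15. The selectivity needed is migration of C1 (push from O6) over C3 (push from O4; C4–C3 is also anti to the leaving group): C1 is fully substituted and its shift creates the conjugated enone, whereas C3 is a methylene and its shift would create an isolated ketone. Epoxide formation and elimination are excluded because both flanking oxygens are cis to the mesylate and neither neighbour of C5 carries hydrogen; aluminium aldolates resist retro-aldol cleavage at low temperature.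

Step 9
Reactants: 13 (3R,3aR,8aS)-3-hydroxy-8a-methyl-3-(propan-2-yl)-2,3,3a,7,8,8a-hexahydroazulen-4(1H)-one
Product: 14 (3R,3aS,8aS)-6,8a-dimethyl-3-(propan-2-yl)-3,4-bis(trimethylsilyloxy)-1,2,3,3a,6,7,8,8a-octahydroazulene (both epimers at the new methyl-bearing carbon)
Conditions: Me2CuLi (3 equiv), TMSCl (5 equiv), THF, −78 to 0 °C
Reagents that add atoms: lithium dimethylcuprate [Li+].C[Cu-]C; chlorotrimethylsilane C[Si](C)(C)Cl
Why: Silyl-chloride-accelerated cuprate conjugate addition to the β-unsubstituted enone with trapping of the enolate as the regiodefined C6=C7 silyl enol ether; the tertiary alkoxide is silylated as well, and the new C8 centre is of no consequence because step 10 erases it.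

Step 10
Reactants: 14 (3R,3aS,8aS)-6,8a-dimethyl-3-(propan-2-yl)-3,4-bis(trimethylsilyloxy)-1,2,3,3a,6,7,8,8a-octahydroazulene
Product: 16 (3R,3aR,8aS)-3-hydroxy-6,8a-dimethyl-3-(propan-2-yl)-2,3,3a,7,8,8a-hexahydroazulen-4(1H)-one, via silyl ether 15 (not isolated)
Conditions: Pd(OAc)2 (1.1 equiv), MeCN, rt; then Bu4NF, AcOH, THF, 0 °C
Reagents that add atoms: none
Why: Saegusa–Ito oxidation: the palladium enolate can eliminate only towards C8, which restores C7=C8 now carrying the methyl; buffered fluoride removes the tertiary silyl ether without the acid or base that would dehydrate or cleave the β-hydroxy ketone.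

Step 11
Reactants: 16 (3R,3aR,8aS)-3-hydroxy-6,8a-dimethyl-3-(propan-2-yl)-2,3,3a,7,8,8a-hexahydroazulen-4(1H)-one
Product: 17 (3R,3aS,4S,8aS)-6,8a-dimethyl-3-(propan-2-yl)-1,2,3,3a,4,7,8,8a-octahydroazulene-3,4-diol
Conditions: Me4NBH(OAc)3, MeCN/AcOH 1:1, −30 °C
Reagents that add atoms: none
Why: Hydroxyl-directed reduction of a β-hydroxy ketone (Evans–Saksena type): ligand exchange at the C4 hydroxyl and internal hydride delivery to the C6 carbonyl from the face of O4 should give the 1,3-anti diol, that is the C6 hydroxyl trans to the C4 hydroxyl and cis to H5; the reagent does not reduce the enone in the 1,4 sense.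

Step 12
Reactants: 17 (3R,3aS,4S,8aS)-6,8a-dimethyl-3-(propan-2-yl)-1,2,3,3a,4,7,8,8a-octahydroazulene-3,4-diol; 18 4-[(tert-butyldimethylsilyl)oxy]benzoic acid
Product: 19 (3R,3aS,4S,8aS)-3-hydroxy-6,8a-dimethyl-3-(propan-2-yl)-1,2,3,3a,4,7,8,8a-octahydroazulen-4-yl 4-[(tert-butyldimethylsilyl)oxy]benzoate
Conditions: DCC, DMAP, CH2Cl2, rt
Reagents that add atoms: none
Why: Steglich esterification; only the secondary allylic hydroxyl should be acylated, the tertiary one being inert, and no stereocentre is touched.

Step 13
Reactants: 19 (3R,3aS,4S,8aS)-3-hydroxy-6,8a-dimethyl-3-(propan-2-yl)-1,2,3,3a,4,7,8,8a-octahydroazulen-4-yl 4-[(tert-butyldimethylsilyl)oxy]benzoate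
Product: 20 (3R,3aS,4S,8aS)-3-hydroxy-6,8a-dimethyl-3-(propan-2-yl)-1,2,3,3a,4,7,8,8a-octahydroazulen-4-yl 4-hydroxybenzoate
Conditions: Bu4NF, AcOH, THF, 0 °C
Reagents that add atoms: none
Why: Fluoride cleavage of the aryl silyl ether is far faster than any reaction of the alkyl benzoate; the acetic acid buffer prevents acyl migration and ester cleavage.

## Compound list

1 | 2-methylcyclohexanone (racemic) | CC1CCCCC1=O | starting material
2 | (R)-1-phenylethylamine | C[C@@H](N)c1ccccc1 | starting material
3 | (1R)-N-(2-methylcyclohexylidene)-1-phenylethanamine (mixture at the ring methine) | CC1CCCCC1=N[C@H](C)c1ccccc1 | intermediate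
4 | methyl vinyl ketone (but-3-en-2-one) | CC(=O)C=C | starting material
5 | (1R)-N-[(2S)-2-methyl-2-(3-oxobutyl)cyclohexylidene]-1-phenylethanamine (Michael adduct imine, not isolated) | CC(=O)CC[C@]1(C)CCCCC1=N[C@H](C)c1ccccc1 | intermediate
6 | (S)-2-methyl-2-(3-oxobutyl)cyclohexan-1-one | CC(=O)CC[C@]1(C)CCCCC1=O | intermediate
7 | (S)-4a-methyl-4,4a,5,6,7,8-hexahydronaphthalen-2(3H)-one | O=C1C=C2CCCC[C@@]2(C)CC1 | intermediate
8 | (S)-4a-methyl-4,4a,5,6-tetrahydronaphthalen-2(3H)-one | O=C1C=C2C=CCC[C@@]2(C)CC1 | intermediate
9 | (2R,4aS)-4a-methyl-2-(propan-2-yl)-2,3,4,4a,5,6-hexahydronaphthalen-2-ol | CC(C)[C@]1(O)CC[C@]2(C)CCC=CC2=C1 | intermediate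
10 | cyclic osmate(VI) ester of 9 across O5/O6, TMEDA complex (not isolated) | CC(C)[C@]1(O)CC[C@]2(C)CCC=C[C@]2(O3)[C@H]1O[Os-2]34(=O)(=O)[N+](C)(C)CC[N+]4(C)C | intermediate
11 | (1S,2R,4aS,8aR)-4a-methyl-2-(propan-2-yl)-1,2,3,4,4a,5,6,8a-octahydronaphthalene-1,2,8a-triol | CC(C)[C@]1(O)CC[C@]2(C)CCC=C[C@]2(O)[C@H]1O | intermediate
12 | (1S,2R,4aS,8aR)-2,8a-dihydroxy-4a-methyl-2-(propan-2-yl)-1,2,3,4,4a,5,6,8a-octahydronaphthalen-1-yl methanesulfonate | CC(C)[C@]1(O)CC[C@]2(C)CCC=C[C@]2(O)[C@H]1OS(C)(=O)=O | intermediate
13 | (3R,3aR,8aS)-3-hydroxy-8a-methyl-3-(propan-2-yl)-2,3,3a,7,8,8a-hexahydroazulen-4(1H)-one | C1=CC(=O)[C@@H]2[C@@](C)(CC1)CC[C@@]2(O)C(C)C | intermediate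
14 | (3R,3aS,8aS)-6,8a-dimethyl-3-(propan-2-yl)-3,4-bis(trimethylsilyloxy)-1,2,3,3a,6,7,8,8a-octahydroazulene (C-6 epimers) | CC1C=C(O[Si](C)(C)C)[C@@H]2[C@@](C)(CC1)CC[C@@]2(O[Si](C)(C)C)C(C)C | intermediate
15 | (3R,3aR,8aS)-6,8a-dimethyl-3-(propan-2-yl)-3-(trimethylsilyloxy)-2,3,3a,7,8,8a-hexahydroazulen-4(1H)-one (not isolated) | CC1=CC(=O)[C@@H]2[C@@](C)(CC1)CC[C@@]2(O[Si](C)(C)C)C(C)C | intermediate
16 | (3R,3aR,8aS)-3-hydroxy-6,8a-dimethyl-3-(propan-2-yl)-2,3,3a,7,8,8a-hexahydroazulen-4(1H)-one | CC1=CC(=O)[C@@H]2[C@@](C)(CC1)CC[C@@]2(O)C(C)C | intermediate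
17 | (3R,3aS,4S,8aS)-6,8a-dimethyl-3-(propan-2-yl)-1,2,3,3a,4,7,8,8a-octahydroazulene-3,4-diol | CC1=C[C@H](O)[C@@H]2[C@@](C)(CC1)CC[C@@]2(O)C(C)C | intermediate
18 | 4-[(tert-butyldimethylsilyl)oxy]benzoic acid | CC(C)(C)[Si](C)(C)Oc1ccc(cc1)C(O)=O | starting material
19 | (3R,3aS,4S,8aS)-3-hydroxy-6,8a-dimethyl-3-(propan-2-yl)-1,2,3,3a,4,7,8,8a-octahydroazulen-4-yl 4-[(tert-butyldimethylsilyl)oxy]benzoate | CC1=C[C@H](OC(=O)c2ccc(O[Si](C)(C)C(C)(C)C)cc2)[C@@H]2[C@@](C)(CC1)CC[C@@]2(O)C(C)C | intermediate
20 | (3R,3aS,4S,8aS)-3-hydroxy-6,8a-dimethyl-3-(propan-2-yl)-1,2,3,3a,4,7,8,8a-octahydroazulen-4-yl 4-hydroxybenzoate | CC1=C[C@H](OC(=O)c2ccc(O)cc2)[C@@H]2[C@@](C)(CC1)CC[C@@]2(O)C(C)C | target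

## Step count and least certain steps

Total step count: 13. Longest linear sequence: 13 steps (1 to 20); 2, 4 and 18 are purchased.

**Step 8 (key step).** The shift may take the wrong course: the alkoxide of O4 can push instead of that of O6, so that C3 migrates and ring B contracts towards an acyl hydrindane. An ethyl group may also be transferred from aluminium to the new ketone, and the cyclopentanol may open by retro-aldol after the shift. All three stem from the free C4 hydroxyl or the Lewis-acidic reagent. The fallback sets out from the osmate ester 10 and removes the free C4 hydroxyl before the triol is released. The tertiary hydroxyl is silylated while O5 and O6 are still bound to osmium (Et3SiOTf, 2,6-lutidine), giving the silylated osmate ester F1. Sulfite cleavage gives the C4 silyl ether diol F2, and mesylation of its secondary hydroxyl gives the mesylate F3. With KHMDS (THF, −78 °C) only O6 can be deprotonated, so only C1 can be pushed, and the product is the silyl-protected hydroxy enone F4, which cannot undergo retro-aldol. HF·pyridine then returns to the route at 13.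

**Step 6.** The osmium reagent may add to the distal, less hindered C7=C8 bond of the diene or to the face anti to CH3-15, because hydrogen-bond delivery has to overcome the steric bias of the angular methyl. The fallback sets out from 7 and removes the second alkene until after the shift. Isopropylcerium addition to 7 gives the allylic alcohol F5. Directed osmylation, now without regiochemical choice, followed by sulfite work-up gives the saturated triol F6; mesylation gives the mesylate F7; and the aluminium-promoted shift gives the saturated hydroxy ketone F8. Dehydrogenation with IBX (DMSO, 70 °C), possible only towards C7/C8, comes back to the route at 13.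

**Step 9.** The lithium or copper alkoxide of the tertiary cyclopentanol may trigger retro-aldol opening before the carbonyl is consumed, or silylation of O4 may stay incomplete and give mixtures. The fallback sets out from 13 and masks the hydroxyl first: Me3SiOTf and 2,6-lutidine at −78 °C give the trimethylsilyl ether F9, and cuprate addition with silyl chloride trapping then comes back to the route at 14.

**Step 11.** Ligand exchange at the hindered tertiary hydroxyl may be too slow, so that hydride is delivered externally with poor or opposite facial selectivity. The fallback sets out from 16 and sets C6 by inversion instead of by the hydride face. Luche reduction (NaBH4, CeCl3, MeOH), or the unwanted fraction of step 11, provides the C6-epimeric diol F10. Mitsunobu esterification of F10 with 18 (PPh3, DIAD, toluene) inverts C6 and comes back to the route at 19.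

## Further compounds

F1 | step 8 | C4 triethylsilyl ether of osmate ester 10 (TMEDA complex) | CC(C)[C@]1(O[Si](CC)(CC)CC)CC[C@]2(C)CCC=C[C@]2(O3)[C@H]1O[Os-2]34(=O)(=O)[N+](C)(C)CC[N+]4(C)C
F2 | step 8 | C4 triethylsilyl ether of triol 11 | CC(C)[C@]1(O[Si](CC)(CC)CC)CC[C@]2(C)CCC=C[C@]2(O)[C@H]1O
F3 | step 8 | C4 triethylsilyl ether of mesylate 12 | CC(C)[C@]1(O[Si](CC)(CC)CC)CC[C@]2(C)CCC=C[C@]2(O)[C@H]1OS(C)(=O)=O
F4 | step 8 | triethylsilyl ether of hydroxy enone 13 | C1=CC(=O)[C@@H]2[C@@](C)(CC1)CC[C@@]2(O[Si](CC)(CC)CC)C(C)C
F5 | step 6 | (2R,4aS)-4a-methyl-2-(propan-2-yl)-2,3,4,4a,5,6,7,8-octahydronaphthalen-2-ol | CC(C)[C@]1(O)CC[C@]2(C)CCCCC2=C1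
F6 | step 6 | 7,8-dihydro analogue of triol 11 (all-cis decalin-1,2,8a-triol) | CC(C)[C@]1(O)CC[C@]2(C)CCCC[C@]2(O)[C@H]1O
F7 | step 6 | 7,8-dihydro analogue of mesylate 12 | CC(C)[C@]1(O)CC[C@]2(C)CCCC[C@]2(O)[C@H]1OS(C)(=O)=O
F8 | step 6 | 5,6-dihydro analogue of enone 13 (trans-fused 3-hydroxy-8a-methyl-3-isopropyl-octahydroazulen-4-one) | C1CC(=O)[C@@H]2[C@@](C)(CC1)CC[C@@]2(O)C(C)C
F9 | step 9 | trimethylsilyl ether of hydroxy enone 13 | C1=CC(=O)[C@@H]2[C@@](C)(CC1)CC[C@@]2(O[Si](C)(C)C)C(C)C
F10 | step 11 | C4 epimer (azulene numbering) of diol 17 | CC1=C[C@@H](O)[C@@H]2[C@@](C)(CC1)CC[C@@]2(O)C(C)C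
A1 | alternative 1 | 1-[(1R,2R,5S)-2-hydroxy-5-methyl-5-(3-methylbut-3-en-1-yl)-2-(propan-2-yl)cyclopentyl]prop-2-en-1-one | C=CC(=O)[C@@H]1[C@@](C)(CCC(C)=C)CC[C@@]1(O)C(C)C
A2 | alternative 2 | (S)-3,6-dimethyl-6-(4-methyl-3-oxopentyl)cyclohept-2-en-1-one | CC1=CC(=O)C[C@](C)(CCC(=O)C(C)C)CC1
A3 | alternative 3 | (3R,3aR,7aS)-3-hydroxy-5,7a-dimethyl-3-(propan-2-yl)octahydro-4H-inden-4-one (C-5 epimers) | CC1C(=O)[C@@H]2[C@@](C)(CC1)CC[C@@]2(O)C(C)C
A4 | alternative 3 | C4=C5 trimethylsilyl enol ether of A3 | CC1=C(O[Si](C)(C)C)[C@@H]2[C@@](C)(CC1)CC[C@@]2(O)C(C)C
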